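**Plan**

- Labels: ring A = 4-hydroxy-3-methoxyphenyl; ring B = 3,5-dimethoxy-4-oxyphenyl; ring C and ring D = benzene and furan rings of the dihydrobenzofuran (O1, C2, C3; C9 = hydroxymethyl carbon on C3); C7', C8', C9' = glycerol chain carried by ring A.
- Cuts: C5–CHO (back to C5–Br), C7'–ring A (aryl Grignard on a Weinreb amide), ring B oxygen–C8' (Mitsunobu ether), O1–C2 (ring D), C2–C3 (aldol).
- Forward: an Evans aldol joins the ring C arylacetyl unit to the ring B aldehyde (C3–C2) and reduction gives the 1,3-diol; ring D then closes through O1–C2; the C8'–O ether, the C7'–ring A bond, reduction at C7', formylation at C5 and desilylation follow.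
- Enabling feature: C2 is benzylic to ring B and para to its free phenol, so the C2 carbinol ionises reversibly to a p-quinone methide that O1 of ring C captures; C3 alone then decides C2.
- Stereochemistry: C3 from (R)-4-benzyl-2-oxazolidinone (boron aldol); C2 trans to C3 by thermodynamic control; C8' from methyl (S)-glycerate with Mitsunobu inversion; C7' by chelation-controlled hydride addition directed by C8'.

Key step: step 11

Remark: the aldol-derived carbinol centre is written with the configuration of the expected syn adduct; its epimer is carried along unchanged, because the ring closure erases this centre.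

**Route**

Step 1
Reactants: 1 5-bromo-2-hydroxy-3-methoxybenzaldehyde
Product: 2 5-bromo-3-methoxy-2-[(triisopropylsilyl)oxy]benzaldehyde
Conditions: iPr3SiCl, imidazole, DMF, rt
Reagents that add atoms: chlorotri(propan-2-yl)silane, CC(C)[Si](Cl)(C(C)C)C(C)C
Why: Imidazole-mediated O-silylation of the phenol; the triisopropylsilyl ether should survive the ylide, dilute acid and hydride steps and is slow to migrate to a neighbouring alkoxide.

Step 2
Reactants: 2 5-bromo-3-methoxy-2-[(triisopropylsilyl)oxy]benzaldehyde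
Product: 3 {4-bromo-2-methoxy-6-[2-methoxyethenyl]phenoxy}triisopropylsilane (E/Z mixture)
Conditions: Ph3P(CH2OMe)Cl, KN(SiMe3)2, THF, 0 °C; then 2, 0 °C → rt
Reagents that add atoms: (methoxymethyl)triphenylphosphonium chloride, COC[P+](c1ccccc1)(c1ccccc1)c1ccccc1.[Cl-]
Why: Wittig olefination with the methoxymethylidene ylide should give the one-carbon-extended enol ether, whose geometry is irrelevant.

Step 3
Reactants: 3 aryl enol ether
Product: 4 2-{5-bromo-3-methoxy-2-[(triisopropylsilyl)oxy]phenyl}acetaldehyde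
Conditions: 2 M aq HCl, THF, 50 °C
Reagents that add atoms: water, O
Why: Acid-catalysed enol ether hydrolysis should release the arylacetaldehyde, aryl triisopropylsilyl ethers being stable to dilute aqueous acid.

Step 4
Reactants: 4 arylacetaldehyde
Product: 5 2-{5-bromo-3-methoxy-2-[(triisopropylsilyl)oxy]phenyl}acetic acid
Conditions: NaClO2, NaH2PO4, 2-methylbut-2-ene, t-BuOH/H2O, rt
Reagents that add atoms: sodium chlorite, [Na+].[O-]Cl=O
Why: Pinnick oxidation takes the aldehyde to the acid under buffered conditions that should leave the silyl ether and the aryl bromide untouched.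

Step 5
Reactants: 5 arylacetic acid; 6 (4R)-4-benzyl-1,3-oxazolidin-2-one
Product: 8 (4R)-4-benzyl-3-(arylacetyl)oxazolidin-2-one, via mixed pivalic anhydride 7 (not isolated)
Conditions: t-BuCOCl, Et3N, THF, −20 °C; then 6, LiCl, −20 °C → rt
Reagents that add atoms: none
Why: N-acylation of the oxazolidinone through the mixed pivalic anhydride under LiCl/Et3N activation should give the imide without strong base.

Step 6
Reactants: 9 syringaldehyde (4-hydroxy-3,5-dimethoxybenzaldehyde)
Product: 10 4-[(tert-butyldimethylsilyl)oxy]-3,5-dimethoxybenzaldehyde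
Conditions: t-BuMe2SiCl, imidazole, DMF, rt
Reagents that add atoms: tert-butyldimethylsilyl chloride, CC(C)(C)[Si](C)(C)Cl
Why: Phenol silylation keeps the aldehyde electrophilic under the amine base of the aldol and gives a group that fluoride removes later.

Step 7
Reactants: 8 arylacetyl imide; 10 silylated syringaldehyde
Product: 12 (2R,3R)-syn-aldol imide, via Z dibutylboron enolate 11 (not isolated)
Conditions: Bu2BOTf, iPr2NEt, CH2Cl2, −78 → 0 °C; then 10, −78 → 0 °C; H2O2, MeOH, NaH2PO4/Na2HPO4 buffer (pH 7), 0 °C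
Reagents that add atoms: none
Why: Evans syn aldol: the Z boron enolate reacts through a chair Zimmerman–Traxler transition state on the face away from the benzyl group, which sets the future C3 (2R in the imide) and a carbinol centre (3R) that is not needed later.

Step 8
Reactants: 12 syn-aldol imide
Product: 13 (1R,2S)-2-aryl-1-aryl-propane-1,3-diol (both phenols silylated)
Conditions: LiBH4, MeOH (1 equiv), THF, 0 °C
Reagents that add atoms: none
Why: Reductive cleavage of the N-acyl oxazolidinone with LiBH4 should give the primary alcohol and return the auxiliary, leaving no enolisable carbonyl next to the future C3.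

Step 9
Reactants: 13 diol
Product: 14 primary tert-butyldiphenylsilyl ether of 13
Conditions: t-BuPh2SiCl, imidazole, CH2Cl2, 0 °C
Reagents that add atoms: tert-butyldiphenylsilyl chloride, CC(C)(C)[Si](Cl)(c1ccccc1)c1ccccc1
Why: The bulky silyl chloride should silylate the primary hydroxyl in preference to the secondary benzylic one, and the cap keeps the C9 oxygen out of steps 11 and 14.

Step 10
Reactants: 14 tris-silyl ether
Product: 15 4-{(1R,2S)-2-(5-bromo-2-hydroxy-3-methoxyphenyl)-3-[(tert-butyldiphenylsilyl)oxy]-1-hydroxypropyl}-2,6-dimethoxyphenol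
Conditions: Bu4NF (2.2 equiv), AcOH (2.2 equiv), THF, 0 °C → rt
Reagents that add atoms: none
Why: Fluoride cleaves aryl silyl ethers far faster than an alkyl tert-butyldiphenylsilyl ether, and the acetic acid buffer keeps the freed phenols protonated so that no quinone methide forms early.

Step 11
Reactants: 15 bis-phenol benzylic alcohol
Product: 17 4-[(2R,3S)-5-bromo-3-{[(tert-butyldiphenylsilyl)oxy]methyl}-7-methoxy-2,3-dihydro-1-benzofuran-2-yl]-2,6-dimethoxyphenol, via p-quinone methide 16 (not isolated)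
Conditions: TsOH·H2O (10 mol %), CH2Cl2 (0.01 M), 0 °C → rt
Reagents that add atoms: none
Why: Protonation of the benzylic hydroxyl and loss of water, pushed by the para phenol of ring B, give p-quinone methide 16, which is planar at C2, so both carbinol epimers of 15 converge. The phenol oxygen O1 of ring C adds to the exocyclic carbon and ring B rearomatises; the closest known reaction type is the acid-mediated cyclodehydration of 2-(2-hydroxyaryl)-1-arylpropane-1,3-diol derivatives to trans-2-aryl-2,3-dihydrobenzofurans, the laboratory counterpart of the ring closure in beta-5 phenol coupling. Ring D closes in a 5-exo-trig mode. The new stereocentre C2 is controlled by C3: attack anti to the silyloxymethyl arm is preferred, and because 17 is itself a para-hydroxybenzyl aryl ether the closure is reversible under the acid, so the mixture should settle on the trans (2R,3S) isomer. The step needs diastereoselectivity at C2 and capture by O1 only; the first rests on C3 and thermodynamic control, the second on the intramolecular five-membered closure, on dilution and on the silyl cap at the C9 oxygen, which also disfavours loss of the C9 arm as formaldehyde to a stilbene.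

Step 12
Reactants: 18 methyl (4S)-2,2-dimethyl-1,3-dioxolane-4-carboxylate
Product: 19 methyl (2S)-2,3-dihydroxypropanoate
Conditions: Dowex 50W (H+ form), MeOH, rt
Reagents that add atoms: none
Why: Acid-catalysed transacetalisation in methanol removes the acetonide without touching the methyl ester or the stereocentre.

Step 13
Reactants: 19 methyl (2S)-glycerate
Product: 20 methyl (2S)-3-[(tert-butyldimethylsilyl)oxy]-2-hydroxypropanoate
Conditions: t-BuMe2SiCl, imidazole, CH2Cl2, 0 °C
Reagents that add atoms: tert-butyldimethylsilyl chloride, CC(C)(C)[Si](C)(C)Cl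
Why: Selective silylation of the primary hydroxyl of the 1,2-diol leaves the less reactive alpha-hydroxy ester hydroxyl free for the ether formation.

Step 14
Reactants: 17 dihydrobenzofuran phenol; 20 silylated methyl (2S)-glycerate
Product: 21 methyl (2R)-2-(aryloxy)-3-[(tert-butyldimethylsilyl)oxy]propanoate
Conditions: PPh3, DIAD, THF, 0 °C → rt
Reagents that add atoms: none
Why: Mitsunobu etherification: the ring B phenol displaces the oxyphosphonium group of the alpha-hydroxy ester in an SN2 step, which inverts (S) to (R) and sets C8'.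

Step 15
Reactants: 21 aryloxy ester
Product: 22 (2R)-2-(aryloxy)-3-[(tert-butyldimethylsilyl)oxy]-N-methoxy-N-methylpropanamide
Conditions: MeNH(OMe)·HCl, iPrMgCl, THF, −20 °C
Reagents that add atoms: N,O-dimethylhydroxylamine hydrochloride, Cl.CNOC
Why: Aminolysis of the ester by the chloromagnesium amide gives the Weinreb amide at a temperature where the C8' proton should stay in place and the electron-rich aryl bromide does not exchange.

Step 16
Reactants: 23 4-bromo-2-methoxyphenol
Product: 24 (4-bromo-2-methoxyphenoxy)(tert-butyl)dimethylsilane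
Conditions: t-BuMe2SiCl, imidazole, DMF, rt
Reagents that add atoms: tert-butyldimethylsilyl chloride, CC(C)(C)[Si](C)(C)Cl
Why: Phenol silylation removes the acidic proton so that the aryl bromide can be converted into a Grignard reagent.

Step 17
Reactants: 22 Weinreb amide; 24 silylated 4-bromo-2-methoxyphenol
Product: 26 (2R)-2-(aryloxy)-1-aryl-3-silyloxypropan-1-one, via arylmagnesium bromide 25 (not isolated)
Conditions: 24, Mg, THF, 50 °C; then 22, THF, 0 °C; aq NH4Cl
Reagents that add atoms: none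
Why: Grignard addition to the Weinreb amide stops at the chelated tetrahedral intermediate, so the ketone appears only on work-up, without over-addition and without exchange at the ring C bromide.

Step 18
Reactants: 26 alpha-aryloxy ketone
Product: 27 (1S,2R)-2-(aryloxy)-1-aryl-3-silyloxypropan-1-ol
Conditions: Zn(BH4)2, Et2O, −30 → 0 °C
Reagents that add atoms: none
Why: Cram-chelate reduction: zinc bridges the ketone oxygen and the C8' aryloxy oxygen, and hydride enters from the side of the C8' hydrogen, which should give the anti (erythro) 7'S alcohol.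

Step 19
Reactants: 27 erythro alcohol
Product: 28 C7' tert-butyldimethylsilyl ether of 27
Conditions: t-BuMe2SiOTf, 2,6-lutidine, CH2Cl2, 0 °C
Reagents that add atoms: tert-butyldimethylsilyl trifluoromethanesulfonate, CC(C)(C)[Si](C)(C)OS(=O)(=O)C(F)(F)F
Why: Silylation of the hindered benzylic hydroxyl with the silyl triflate removes the last acidic proton before the lithiation.

Step 20
Reactants: 28 persilylated aryl bromide
Product: 30 persilylated C5 carbaldehyde, via C5 aryllithium 29 (not isolated)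
Conditions: t-BuLi (2.1 equiv), THF, −78 °C; DMF, −78 → 0 °C; aq NH4Cl
Reagents that add atoms: N,N-dimethylformamide, CN(C)C=O
Why: Bromine–lithium exchange at −78 °C is faster than any deprotonation, and DMF formylates the aryllithium (Bouveault aldehyde synthesis).

Step 21
Reactants: 30 persilylated aldehyde
Product: 31 target, (2R,3S)-2-(4-{[(1S,2R)-1,3-dihydroxy-1-(4-hydroxy-3-methoxyphenyl)propan-2-yl]oxy}-3,5-dimethoxyphenyl)-3-(hydroxymethyl)-7-methoxy-2,3-dihydro-1-benzofuran-5-carbaldehyde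
Conditions: Bu4NF, AcOH, THF, rt
Reagents that add atoms: none
Why: Fluoride-mediated global desilylation, buffered with acetic acid so that the aldehyde and the para-hydroxybenzyl alcohol of ring A do not meet basic fluoride.

**Compound list**

1 | 5-bromo-2-hydroxy-3-methoxybenzaldehyde | COc1cc(Br)cc(C=O)c1O | starting material
2 | 5-bromo-3-methoxy-2-[(triisopropylsilyl)oxy]benzaldehyde | COc1cc(Br)cc(C=O)c1O[Si](C(C)C)(C(C)C)C(C)C | intermediate
3 | {4-bromo-2-methoxy-6-[2-methoxyethenyl]phenoxy}triisopropylsilane, E/Z mixture | COC=Cc1cc(Br)cc(OC)c1O[Si](C(C)C)(C(C)C)C(C)C | intermediate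
4 | 2-{5-bromo-3-methoxy-2-[(triisopropylsilyl)oxy]phenyl}acetaldehyde | COc1cc(Br)cc(CC=O)c1O[Si](C(C)C)(C(C)C)C(C)C | intermediate
5 | 2-{5-bromo-3-methoxy-2-[(triisopropylsilyl)oxy]phenyl}acetic acid | COc1cc(Br)cc(CC(=O)O)c1O[Si](C(C)C)(C(C)C)C(C)C | intermediate
6 | (4R)-4-benzyl-1,3-oxazolidin-2-one | O=C1N[C@H](Cc2ccccc2)CO1 | starting material
7 | 2-{5-bromo-3-methoxy-2-[(triisopropylsilyl)oxy]phenyl}acetic pivalic anhydride (not isolated) | COc1cc(Br)cc(CC(=O)OC(=O)C(C)(C)C)c1O[Si](C(C)C)(C(C)C)C(C)C | intermediate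
8 | (4R)-4-benzyl-3-(2-{5-bromo-3-methoxy-2-[(triisopropylsilyl)oxy]phenyl}acetyl)-1,3-oxazolidin-2-one | COc1cc(Br)cc(CC(=O)N2[C@H](Cc3ccccc3)COC2=O)c1O[Si](C(C)C)(C(C)C)C(C)C | intermediate
9 | syringaldehyde (4-hydroxy-3,5-dimethoxybenzaldehyde) | COc1cc(C=O)cc(OC)c1O | starting material
10 | 4-[(tert-butyldimethylsilyl)oxy]-3,5-dimethoxybenzaldehyde | COc1cc(C=O)cc(OC)c1O[Si](C)(C)C(C)(C)C | intermediate
11 | Z dibutylboron enolate of 8 (not isolated) | COc1cc(Br)cc(/C=C(\OB(CCCC)CCCC)N2[C@H](Cc3ccccc3)COC2=O)c1O[Si](C(C)C)(C(C)C)C(C)C | intermediate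
12 | (4R)-4-benzyl-3-[(2R,3R)-2-{5-bromo-3-methoxy-2-[(triisopropylsilyl)oxy]phenyl}-3-{4-[(tert-butyldimethylsilyl)oxy]-3,5-dimethoxyphenyl}-3-hydroxypropanoyl]-1,3-oxazolidin-2-one | COc1cc(Br)cc([C@H]([C@@H](O)c2cc(OC)c(O[Si](C)(C)C(C)(C)C)c(OC)c2)C(=O)N2[C@H](Cc3ccccc3)COC2=O)c1O[Si](C(C)C)(C(C)C)C(C)C | intermediate
13 | (1R,2S)-2-{5-bromo-3-methoxy-2-[(triisopropylsilyl)oxy]phenyl}-1-{4-[(tert-butyldimethylsilyl)oxy]-3,5-dimethoxyphenyl}propane-1,3-diol | COc1cc(Br)cc([C@H]([C@@H](O)c2cc(OC)c(O[Si](C)(C)C(C)(C)C)c(OC)c2)CO)c1O[Si](C(C)C)(C(C)C)C(C)C | intermediate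
14 | (1R,2S)-2-{5-bromo-3-methoxy-2-[(triisopropylsilyl)oxy]phenyl}-1-{4-[(tert-butyldimethylsilyl)oxy]-3,5-dimethoxyphenyl}-3-[(tert-butyldiphenylsilyl)oxy]propan-1-ol | COc1cc(Br)cc([C@H]([C@@H](O)c2cc(OC)c(O[Si](C)(C)C(C)(C)C)c(OC)c2)CO[Si](c2ccccc2)(c2ccccc2)C(C)(C)C)c1O[Si](C(C)C)(C(C)C)C(C)C | intermediate
15 | 4-{(1R,2S)-2-(5-bromo-2-hydroxy-3-methoxyphenyl)-3-[(tert-butyldiphenylsilyl)oxy]-1-hydroxypropyl}-2,6-dimethoxyphenol | COc1cc(Br)cc([C@H]([C@@H](O)c2cc(OC)c(O)c(OC)c2)CO[Si](c2ccccc2)(c2ccccc2)C(C)(C)C)c1O | intermediate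
16 | 4-{(2S)-2-(5-bromo-2-hydroxy-3-methoxyphenyl)-3-[(tert-butyldiphenylsilyl)oxy]propylidene}-2,6-dimethoxycyclohexa-2,5-dien-1-one (not isolated) | COc1cc(Br)cc([C@H](C=C2C=C(OC)C(=O)C(OC)=C2)CO[Si](c2ccccc2)(c2ccccc2)C(C)(C)C)c1O | intermediate
17 | 4-[(2R,3S)-5-bromo-3-{[(tert-butyldiphenylsilyl)oxy]methyl}-7-methoxy-2,3-dihydro-1-benzofuran-2-yl]-2,6-dimethoxyphenol | COc1cc(cc(OC)c1O)[C@@H]2Oc3c(OC)cc(Br)cc3[C@H]2CO[Si](c4ccccc4)(c5ccccc5)C(C)(C)C | intermediate
18 | methyl (4S)-2,2-dimethyl-1,3-dioxolane-4-carboxylate | COC(=O)[C@@H]1COC(C)(C)O1 | starting material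
19 | methyl (2S)-2,3-dihydroxypropanoate | COC(=O)[C@@H](O)CO | intermediate
20 | methyl (2S)-3-[(tert-butyldimethylsilyl)oxy]-2-hydroxypropanoate | COC(=O)[C@@H](O)CO[Si](C)(C)C(C)(C)C | intermediate
21 | methyl (2R)-2-{4-[(2R,3S)-5-bromo-3-{[(tert-butyldiphenylsilyl)oxy]methyl}-7-methoxy-2,3-dihydro-1-benzofuran-2-yl]-2,6-dimethoxyphenoxy}-3-[(tert-butyldimethylsilyl)oxy]propanoate | COC(=O)[C@@H](CO[Si](C)(C)C(C)(C)C)Oc1c(OC)cc(cc1OC)[C@@H]2Oc3c(OC)cc(Br)cc3[C@H]2CO[Si](c4ccccc4)(c5ccccc5)C(C)(C)C | intermediate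
22 | (2R)-2-{4-[(2R,3S)-5-bromo-3-{[(tert-butyldiphenylsilyl)oxy]methyl}-7-methoxy-2,3-dihydro-1-benzofuran-2-yl]-2,6-dimethoxyphenoxy}-3-[(tert-butyldimethylsilyl)oxy]-N-methoxy-N-methylpropanamide | CON(C)C(=O)[C@@H](CO[Si](C)(C)C(C)(C)C)Oc1c(OC)cc(cc1OC)[C@@H]2Oc3c(OC)cc(Br)cc3[C@H]2CO[Si](c4ccccc4)(c5ccccc5)C(C)(C)C | intermediate
23 | 4-bromo-2-methoxyphenol | COc1cc(Br)ccc1O | starting material
24 | (4-bromo-2-methoxyphenoxy)(tert-butyl)dimethylsilane | COc1cc(Br)ccc1O[Si](C)(C)C(C)(C)C | intermediate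
25 | {4-[(tert-butyldimethylsilyl)oxy]-3-methoxyphenyl}magnesium bromide (not isolated) | COc1cc([Mg]Br)ccc1O[Si](C)(C)C(C)(C)C | intermediate
26 | (2R)-2-{4-[(2R,3S)-5-bromo-3-{[(tert-butyldiphenylsilyl)oxy]methyl}-7-methoxy-2,3-dihydro-1-benzofuran-2-yl]-2,6-dimethoxyphenoxy}-3-[(tert-butyldimethylsilyl)oxy]-1-{4-[(tert-butyldimethylsilyl)oxy]-3-methoxyphenyl}propan-1-one | COc1cc(ccc1O[Si](C)(C)C(C)(C)C)C(=O)[C@@H](CO[Si](C)(C)C(C)(C)C)Oc6c(OC)cc(cc6OC)[C@@H]2Oc3c(OC)cc(Br)cc3[C@H]2CO[Si](c4ccccc4)(c5ccccc5)C(C)(C)C | intermediate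
27 | (1S,2R)-2-{4-[(2R,3S)-5-bromo-3-{[(tert-butyldiphenylsilyl)oxy]methyl}-7-methoxy-2,3-dihydro-1-benzofuran-2-yl]-2,6-dimethoxyphenoxy}-3-[(tert-butyldimethylsilyl)oxy]-1-{4-[(tert-butyldimethylsilyl)oxy]-3-methoxyphenyl}propan-1-ol | COc1cc(ccc1O[Si](C)(C)C(C)(C)C)[C@H](O)[C@@H](CO[Si](C)(C)C(C)(C)C)Oc6c(OC)cc(cc6OC)[C@@H]2Oc3c(OC)cc(Br)cc3[C@H]2CO[Si](c4ccccc4)(c5ccccc5)C(C)(C)C | intermediate
28 | (2R,3S)-5-bromo-2-(4-{[(1S,2R)-1,3-bis[(tert-butyldimethylsilyl)oxy]-1-{4-[(tert-butyldimethylsilyl)oxy]-3-methoxyphenyl}propan-2-yl]oxy}-3,5-dimethoxyphenyl)-3-{[(tert-butyldiphenylsilyl)oxy]methyl}-7-methoxy-2,3-dihydro-1-benzofuran | COc1cc(ccc1O[Si](C)(C)C(C)(C)C)[C@H](O[Si](C)(C)C(C)(C)C)[C@@H](CO[Si](C)(C)C(C)(C)C)Oc6c(OC)cc(cc6OC)[C@@H]2Oc3c(OC)cc(Br)cc3[C@H]2CO[Si](c4ccccc4)(c5ccccc5)C(C)(C)C | intermediate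
29 | C5 aryllithium derived from 28 (lithium in place of bromine; not isolated) | COc1cc(ccc1O[Si](C)(C)C(C)(C)C)[C@H](O[Si](C)(C)C(C)(C)C)[C@@H](CO[Si](C)(C)C(C)(C)C)Oc6c(OC)cc(cc6OC)[C@@H]2Oc3c(OC)cc([Li])cc3[C@H]2CO[Si](c4ccccc4)(c5ccccc5)C(C)(C)C | intermediate
30 | (2R,3S)-2-(4-{[(1S,2R)-1,3-bis[(tert-butyldimethylsilyl)oxy]-1-{4-[(tert-butyldimethylsilyl)oxy]-3-methoxyphenyl}propan-2-yl]oxy}-3,5-dimethoxyphenyl)-3-{[(tert-butyldiphenylsilyl)oxy]methyl}-7-methoxy-2,3-dihydro-1-benzofuran-5-carbaldehyde | COc1cc(ccc1O[Si](C)(C)C(C)(C)C)[C@H](O[Si](C)(C)C(C)(C)C)[C@@H](CO[Si](C)(C)C(C)(C)C)Oc6c(OC)cc(cc6OC)[C@@H]2Oc3c(OC)cc(C=O)cc3[C@H]2CO[Si](c4ccccc4)(c5ccccc5)C(C)(C)C | intermediate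
31 | (2R,3S)-2-(4-{[(1S,2R)-1,3-dihydroxy-1-(4-hydroxy-3-methoxyphenyl)propan-2-yl]oxy}-3,5-dimethoxyphenyl)-3-(hydroxymethyl)-7-methoxy-2,3-dihydro-1-benzofuran-5-carbaldehyde | COc1cc([C@H](O)[C@@H](CO)Oc2c(OC)cc([C@@H]3Oc4c(OC)cc(C=O)cc4[C@H]3CO)cc2OC)ccc1O | target

**Step count and risks**

Total step count: 21. Longest linear sequence: 17 steps (steps 1–5, 7–11, 14, 15, 17–21).

Steps most likely to fail:

Step 14. The doubly ortho-substituted ring B phenol may attack the oxyphosphonium ion too slowly, so that the activated hydroxy ester is lost by elimination or by capture of the hydrazide anion. The fallback sets out from 20, which is converted with Tf2O and 2,6-lutidine (CH2Cl2, −78 °C) into methyl (2S)-3-[(tert-butyldimethylsilyl)oxy]-2-[(trifluoromethanesulfonyl)oxy]propanoate F1. The caesium phenoxide of 17 (Cs2CO3, MeCN, −20 °C) then displaces the triflate in an SN2 reaction with inversion at the ester alpha-carbon. The fallback comes back to the route at 21.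

Step 18. Facial selectivity may be poor if the aryloxy oxygen binds zinc only weakly, since an open Felkin–Anh transition state would lead towards the threo 7'R epimer. The fallback sets out from 22 and avoids the ketone. Reduction with iBu2AlH (THF, −78 °C) should give the aldehyde (2R)-2-{4-[(2R,3S)-5-bromo-3-{[(tert-butyldiphenylsilyl)oxy]methyl}-7-methoxy-2,3-dihydro-1-benzofuran-2-yl]-2,6-dimethoxyphenoxy}-3-[(tert-butyldimethylsilyl)oxy]propanal F2. To it is added {4-[(tert-butyldimethylsilyl)oxy]-3-methoxyphenyl}lithium F3, made from 24 and t-BuLi in Et2O at −78 °C. Under these non-chelating conditions the aryl group should enter anti to the aryloxy substituent (Felkin–Anh), which gives the same (1S,2R) alcohol. The fallback comes back to the route at 27.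

Step 11. Under acid the quinone methide or the benzylic cation may be captured between molecules by the electron-rich rings (oligomers), or the cation may fragment with loss of the C9 arm. The fallback sets out from 15 and keeps the same ring closure but separates activation from closure. Me3SiBr (CH2Cl2, 0 °C) should convert the benzylic alcohol into 4-{(2S)-1-bromo-2-(5-bromo-2-hydroxy-3-methoxyphenyl)-3-[(tert-butyldiphenylsilyl)oxy]propyl}-2,6-dimethoxyphenol F4. Stirring a dilute solution of F4 with aq NaHCO3 eliminates HBr to give quinone methide 16 without acid and at low stationary concentration, and O1 closes ring D. The fallback comes back to the route at 17; a short exposure to catalytic TsOH would equilibrate any cis isomer.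

**Further compounds**

F1 | step 14 | methyl (2S)-3-[(tert-butyldimethylsilyl)oxy]-2-[(trifluoromethanesulfonyl)oxy]propanoate | COC(=O)[C@H](CO[Si](C)(C)C(C)(C)C)OS(=O)(=O)C(F)(F)F
F2 | step 18 | (2R)-2-{4-[(2R,3S)-5-bromo-3-{[(tert-butyldiphenylsilyl)oxy]methyl}-7-methoxy-2,3-dihydro-1-benzofuran-2-yl]-2,6-dimethoxyphenoxy}-3-[(tert-butyldimethylsilyl)oxy]propanal | O=C[C@@H](CO[Si](C)(C)C(C)(C)C)Oc1c(OC)cc(cc1OC)[C@@H]2Oc3c(OC)cc(Br)cc3[C@H]2CO[Si](c4ccccc4)(c5ccccc5)C(C)(C)C
F3 | step 18 | {4-[(tert-butyldimethylsilyl)oxy]-3-methoxyphenyl}lithium | COc1cc([Li])ccc1O[Si](C)(C)C(C)(C)C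
F4 | step 11 | 4-{(2S)-1-bromo-2-(5-bromo-2-hydroxy-3-methoxyphenyl)-3-[(tert-butyldiphenylsilyl)oxy]propyl}-2,6-dimethoxyphenol (both C1 epimers) | COc1cc(Br)cc([C@H](C(Br)c2cc(OC)c(O)c(OC)c2)CO[Si](c3ccccc3)(c4ccccc4)C(C)(C)C)c1O
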